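**Strategy.** The route rests on cutting the outer 7-hydroxy-2,3-dihydrobenzofuran across O1–C7a and C2–C3. The precursor is a diarylmethane in which future C3 is the CH2 between ring B (its benzo ring) and the 3,5-dioxygenated ring, C7a bears fluorine and C5 an ester. The key step exploits two features: C3 is doubly benzylic, and C7a lies para to C5, the atom through which this unit joins the rest, so the ester that later becomes that link activates the fluoride. In one pot the carbanion adds to 4-(benzyloxy)benzaldehyde and the alkoxide closes the ring by SNAr, trans. The resolved fragment is joined to an enantiopure tetraaryloxolane; a sulfur ylide [4+1] annulation closes the inner dihydrobenzofuran.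

Key step: step 4

Assumption on the structure: the target is taken exactly as its SMILES encodes it, so the outer dihydrobenzofuran carries its free hydroxyl at C7 (next to the ring oxygen) and is attached through C5.
Assumption on supply: ester 1 and sulfide 31 are treated as commercial (1 is otherwise one esterification from 3-bromo-4-fluorobenzoic acid).
Racemic compounds 10, 11 and 13 are drawn as the (2R,3R) enantiomer.

**Fragment 1 (outer dihydrobenzofuran)**

Step 1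
Reactants: 1 tert-butyl 3-bromo-4-fluorobenzoate
Product: 3 tert-butyl 3-bromo-4-fluoro-5-hydroxybenzoate, via arylboronic pinacol ester 2 (not isolated)
Conditions: [Ir(OMe)(cod)]2 (cat.), 4,4'-di-tert-butyl-2,2'-bipyridine, B2pin2, THF, 80 °C; then KHSO5 (Oxone), acetone/H2O, 0 °C
Reagents that add atoms: potassium peroxymonosulfate, [K+].[O-]S(=O)(=O)OO
Why: Iridium-catalysed C–H borylation is sterically controlled and should go to C5, the only ring C–H without a large ortho neighbour (the small fluorine is tolerated), and the boronate is oxidised in the same flask to the phenol (C–H borylation/oxidation).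

Step 2
Reactants: 3 tert-butyl 3-bromo-4-fluoro-5-hydroxybenzoate
Product: 4 tert-butyl 3-(benzyloxy)-5-bromo-4-fluorobenzoate
Conditions: BnBr, K2CO3, DMF, 25 °C
Reagents that add atoms: benzyl bromide, BrCc1ccccc1
Why: Williamson ether synthesis (SN2 of the phenoxide on benzyl bromide) protects the oxygen that becomes the free 7-hydroxyl of ring B.

Step 3
Reactants: 4 tert-butyl 3-(benzyloxy)-5-bromo-4-fluorobenzoate; 5 3,5-bis(benzyloxy)benzyl bromide
Product: 7 tert-butyl 3-(benzyloxy)-5-[3,5-bis(benzyloxy)benzyl]-4-fluorobenzoate, via benzylzinc bromide 6 (not isolated)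
Conditions: 5, Zn dust, LiCl, THF, 25 °C; then 4, Pd(OAc)2 (cat.), 2-dicyclohexylphosphino-2',6'-dimethoxybiphenyl, THF, 50 °C
Reagents that add atoms: none
Why: Negishi sp3–sp2 cross-coupling of the benzylic zinc reagent with the aryl bromide installs the diarylmethane while the fluoride and the tert-butyl ester stay untouched.

Step 4
Reactants: 7 tert-butyl 3-(benzyloxy)-5-[3,5-bis(benzyloxy)benzyl]-4-fluorobenzoate; 8 4-(benzyloxy)benzaldehyde
Product: 10 tert-butyl rac-(2R,3R)-7-(benzyloxy)-2-[4-(benzyloxy)phenyl]-3-[3,5-bis(benzyloxy)phenyl]-2,3-dihydro-1-benzofuran-5-carboxylate, via lithium alkoxide 9 (not isolated)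
Conditions: LiN(i-Pr)2, THF, −78 → −40 °C; then 8, −78 °C; then DMPU, −78 → 25 °C
Reagents that add atoms: none
Why: LiN(i-Pr)2 removes a proton from the CH2 between ring B and the 3,5-dioxygenated ring (future C3), the diarylmethyl anion adds to the aldehyde carbon (future C2) to give alkoxide 9, and this oxygen attacks C7a ipso to fluorine through a Meisenheimer complex stabilised by the para ester at C5, so that C2–C3 and O1–C7a form in one flask as a formal anionic [3+2] annulation. The closest known reaction type is the domino benzylic deprotonation/addition to C=O or C=N/intramolecular SNAr of ortho-fluorobenzyl anions used for indolines, azaindolines and benzofurans. The furan ring closes in the 5-exo-trig mode by addition–elimination at the arene carbon. C2 and C3 are set relative to each other: the carbonyl addition is reversible for so stabilised a carbanion while ring closure is not, and the closure that keeps the two aryl groups on opposite faces of the forming ring should be the faster, so the trans-2,3 isomer should prevail (the product is racemic; residual cis isomer is converged in step 5 and the absolute configuration is secured in step 6). The step needs chemoselectivity for deprotonation and SNAr over attack on the ester and over dehydration of 9 to a triarylethene, which the tert-butyl ester and the para-activated, low-temperature SNAr should secure; with one fluoride and both positions ortho to it substituted, regiochemistry is fixed and no aryne can form.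

Step 5
Reactants: 10 tert-butyl rac-(2R,3R)-dihydrobenzofuran-5-carboxylate
Product: 11 rac-(2R,3R)-7-(benzyloxy)-2-[4-(benzyloxy)phenyl]-3-[3,5-bis(benzyloxy)phenyl]-2,3-dihydro-1-benzofuran-5-carboxylic acid
Conditions: CF3CO2H, CH2Cl2, 0 → 25 °C
Reagents that add atoms: none
Why: Acidolysis of the tert-butyl ester (E1 loss of 2-methylpropene) frees the acid, and in the same acid the C2–O bond of any cis isomer ionises reversibly to the para-alkoxybenzyl cation and recloses to the more stable trans-2,3 isomer, so the relative configuration converges.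

Step 6
Reactants: 11 rac-(2R,3R)-dihydrobenzofuran-5-carboxylic acid; 12 (S)-2-(methoxymethyl)pyrrolidine
Product: 14 (2R,3R)-dihydrobenzofuran-5-carboxylic acid (S)-2-(methoxymethyl)pyrrolidine amide, via acid chloride 13 (not isolated)
Conditions: (COCl)2, DMF (cat.), CH2Cl2, 0 °C; then 12, Et3N, CH2Cl2, 0 → 25 °C; separation of the two diastereomers (crystallisation or chromatography on silica)
Reagents that add atoms: none
Why: Amidation through the acid chloride with the enantiopure amine turns the racemate into two diastereomeric amides whose separation fixes the (2R,3R) configuration of the outer dihydrobenzofuran by resolution, and the tertiary amide later serves as the acyl donor.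

**Fragment 2 (tetraaryloxolane)**

Step 7
Reactants: 15 3,5-bis(benzyloxy)benzaldehyde
Product: 16 3,5-bis(benzyloxy)-2-bromobenzaldehyde
Conditions: N-bromosuccinimide, MeCN, 0 → 25 °C
Reagents that add atoms: N-bromosuccinimide, O=C1CCC(=O)N1Br
Why: Electrophilic aromatic bromination should go to C2, which is para to one benzyloxy group and ortho to the other and less hindered than C4 between the two ethers.

Step 8
Reactants: 15 3,5-bis(benzyloxy)benzaldehyde
Product: 17 rac-1-[3,5-bis(benzyloxy)phenyl]prop-2-en-1-ol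
Conditions: CH2=CHMgBr, THF, −78 → 0 °C
Reagents that add atoms: vinylmagnesium bromide, C=C[Mg]Br
Why: 1,2-Addition of the vinyl Grignard reagent gives the racemic aryl vinyl carbinol, whose stereocenter is erased on ionisation in step 10.

Step 9
Reactants: 16 3,5-bis(benzyloxy)-2-bromobenzaldehyde
Product: 19 2-[3,5-bis(benzyloxy)-2-bromophenyl]acetaldehyde, via enol ether 18 (not isolated)
Conditions: Ph3P(CH2OMe)Cl, KOt-Bu, THF, 0 °C; then aq. HCl, THF, 25 °C
Reagents that add atoms: (methoxymethyl)triphenylphosphonium chloride, COC[P+](c1ccccc1)(c1ccccc1)c1ccccc1.[Cl-]; water, O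
Why: Wittig methoxymethylenation followed by hydrolysis of the enol ether lengthens the aldehyde by one carbon (homologation).

Step 10
Reactants: 19 2-[3,5-bis(benzyloxy)-2-bromophenyl]acetaldehyde; 17 rac-1-[3,5-bis(benzyloxy)phenyl]prop-2-en-1-ol
Product: 20 (2S,3R)-2-[3,5-bis(benzyloxy)-2-bromophenyl]-3-[3,5-bis(benzyloxy)phenyl]pent-4-enal
Conditions: [Ir(cod)Cl]2 (cat.), (S)-BINOL-derived 5H-dibenzo[b,f]azepin-5-yl phosphoramidite (phosphorus–olefin ligand, cat.), (S)-2-[diphenyl(trimethylsilyloxy)methyl]pyrrolidine (cat.), (MeO)2P(O)OH, ClCH2CH2Cl, 25 °C (ligand/amine enantiomer pair chosen for 2S,3R)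
Reagents that add atoms: none
Why: Stereodivergent dual iridium/amine α-allylation: racemic 17 ionises to a chiral iridium π-allyl complex that is attacked at its benzylic terminus by the chiral enamine of 19, so the phosphoramidite sets C3 and the pyrrolidine sets C2 independently, and the pair is chosen to give the (2S,3R) isomer that holds the two aryl-bearing centres of the oxolane (its later C3 and C4, cis).

Step 11
Reactants: 20 (2S,3R)-pentenal
Product: 21 (2S,3R)-1-[4-(benzyloxy)phenyl]-2-[3,5-bis(benzyloxy)-2-bromophenyl]-3-[3,5-bis(benzyloxy)phenyl]pent-4-en-1-ol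
Conditions: 4-BnOC6H4MgBr, THF, −78 °C
Reagents that add atoms: 4-(benzyloxy)phenylmagnesium bromide, Br[Mg]c1ccc(OCc2ccccc2)cc1
Why: 1,2-Addition of the aryl Grignard reagent at low temperature consumes the epimerisable α-aryl aldehyde; the new carbinol centre forms as a mixture, which is harmless because it is re-equilibrated in step 13.

Step 12
Reactants: 21 (2S,3R)-pentenol
Product: 23 (3R,4S)-5-[4-(benzyloxy)phenyl]-4-[3,5-bis(benzyloxy)-2-bromophenyl]-3-[3,5-bis(benzyloxy)phenyl]oxolan-2-ol, via hydroxy aldehyde 22 (not isolated)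
Conditions: OsO4 (cat.), NaIO4, 2,6-lutidine, dioxane/H2O, 25 °C
Reagents that add atoms: sodium periodate, [Na+].[O-]I(=O)(=O)=O
Why: Lemieux–Johnson cleavage (dihydroxylation/periodate) of the terminal alkene gives the γ-hydroxy aldehyde, which closes spontaneously to the five-membered lactol.

Step 13
Reactants: 23 (3R,4S)-lactol
Product: 25 (2R,3S,4R,5S)-2,5-bis[4-(benzyloxy)phenyl]-3-[3,5-bis(benzyloxy)-2-bromophenyl]-4-[3,5-bis(benzyloxy)phenyl]oxolane, via diol 24 (not isolated)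
Conditions: 4-BnOC6H4MgBr (excess), THF, 0 °C; then camphorsulfonic acid (cat.), CH2Cl2, 0 → 25 °C
Reagents that add atoms: 4-(benzyloxy)phenylmagnesium bromide, Br[Mg]c1ccc(OCc2ccccc2)cc1
Why: The Grignard reagent adds to the open aldehyde form of the lactol, and mild acid then ionises a para-alkoxybenzylic carbinol so that the other hydroxyl closes the oxolane (SN1 cyclodehydration, 5-exo); because this closure is reversible, both 4-(benzyloxy)phenyl groups should settle trans to their ring neighbours while C3 and C4 keep the cis relation set in step 10.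

**Union and completion**

Step 14
Reactants: 25 oxolane aryl bromide; 14 (2R,3R)-amide
Product: 27 diaryl ketone joining the oxolane-bearing ring to C5 of the outer dihydrobenzofuran, via aryllithium 26 (not isolated)
Conditions: t-BuLi (2 equiv), THF, −78 °C; then 14, −78 → 0 °C; aq. NH4Cl
Reagents that add atoms: none
Why: Bromine–lithium exchange and addition of the aryllithium to the tertiary amide give a tetrahedral intermediate, chelated by the methoxymethyl group, that collapses to the ketone only on work-up (ketone synthesis from an amide) without touching any stereocenter.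

Step 15
Reactants: 27 diaryl ketone
Product: 28 ortho-hydroxy diaryl ketone
Conditions: MgBr2·OEt2, toluene/Et2O, 60 °C
Reagents that add atoms: none
Why: Magnesium bromide chelates between the ketone oxygen and the one benzyloxy group ortho to it, so bromide removes only that benzyl group (chelation-controlled ether cleavage) and frees the phenol needed for ring closure.

Step 16
Reactants: 28 ortho-hydroxy diaryl ketone
Product: 30 ortho-hydroxybenzhydryl 4-tolyl sulfone, via carbinol 29 (not isolated)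
Conditions: NaBH4, THF/MeOH, 0 → 25 °C; then 4-MeC6H4SO2H, CH2Cl2, 25 °C
Reagents that add atoms: 4-methylbenzenesulfinic acid, Cc1ccc(cc1)S(O)=O
Why: Hydride reduction gives the ortho-hydroxybenzhydrol, which the sulfinic acid converts by loss of water (through the ortho-quinone methide) into the sulfone, a base-labile quinone methide precursor; the new centre is a mixture and is planarised in step 18.

Step 17
Reactants: 31 (1R,4R,5R)-isothiocineole; 32 4-(benzyloxy)benzyl bromide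
Product: 33 S-[4-(benzyloxy)benzyl]isothiocineolium trifluoromethanesulfonate
Conditions: LiO3SCF3, CH2Cl2/H2O, 25 °C
Reagents that add atoms: lithium trifluoromethanesulfonate, [Li+].[O-]S(=O)(=O)C(F)(F)F
Why: SN2 alkylation of the sulfide by the benzylic bromide with exchange of the anion gives the benzylsulfonium salt, expected as one diastereomer at sulfur.

Step 18
Reactants: 30 ortho-hydroxybenzhydryl sulfone; 33 sulfonium salt
Product: 36 deca-O-benzyl derivative of the target, via quinone methide 34 (not isolated), via sulfonium ylide 35 (not isolated)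
Conditions: Cs2CO3, CH2Cl2, −20 → 25 °C
Reagents that add atoms: none
Why: Cs2CO3 eliminates sulfinate from 30 to the ortho-quinone methide 34 and deprotonates 33 to ylide 35; conjugate addition of the ylide carbon to the methide carbon and 5-exo-tet displacement of the sulfide by the phenoxide ([4+1] annulation) close the inner dihydrobenzofuran trans, and the terpene-derived sulfide selects the faces so that C3 and C2 should form as (3S,2S), reagent control being expected to override the bias of the neighbouring oxolane.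

Step 19
Reactants: 36 deca-O-benzyl derivative of the target
Product: 37 target
Conditions: H2 (1 atm), Pd(OH)2/C, THF/MeOH, 25 °C
Reagents that add atoms: none
Why: Hydrogenolysis should cleave the ten primary benzyl aryl ethers much faster than the secondary benzylic C–O bonds of the three oxygen rings, so the phenols are freed without change at any stereocenter.

**Compound list**

1 | tert-butyl 3-bromo-4-fluorobenzoate | CC(C)(C)OC(=O)c1ccc(F)c(Br)c1 | starting material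
2 | tert-butyl 3-bromo-4-fluoro-5-(4,4,5,5-tetramethyl-1,3,2-dioxaborolan-2-yl)benzoate | CC(C)(C)OC(=O)c1cc(Br)c(F)c(B2OC(C)(C)C(C)(C)O2)c1 | intermediate
3 | tert-butyl 3-bromo-4-fluoro-5-hydroxybenzoate | CC(C)(C)OC(=O)c1cc(O)c(F)c(Br)c1 | intermediate
4 | tert-butyl 3-(benzyloxy)-5-bromo-4-fluorobenzoate | CC(C)(C)OC(=O)c1cc(OCc2ccccc2)c(F)c(Br)c1 | intermediate
5 | 3,5-bis(benzyloxy)benzyl bromide | BrCc1cc(OCc2ccccc2)cc(OCc2ccccc2)c1 | starting material
6 | [3,5-bis(benzyloxy)benzyl]zinc bromide | Br[Zn]Cc1cc(OCc2ccccc2)cc(OCc2ccccc2)c1 | intermediate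
7 | tert-butyl 3-(benzyloxy)-5-[3,5-bis(benzyloxy)benzyl]-4-fluorobenzoate | CC(C)(C)OC(=O)c1cc(OCc2ccccc2)c(F)c(Cc2cc(OCc3ccccc3)cc(OCc3ccccc3)c2)c1 | intermediate
8 | 4-(benzyloxy)benzaldehyde | O=Cc1ccc(OCc2ccccc2)cc1 | starting material
9 | lithium 1-[4-(benzyloxy)phenyl]-2-[3-(benzyloxy)-5-(tert-butoxycarbonyl)-2-fluorophenyl]-2-[3,5-bis(benzyloxy)phenyl]ethan-1-olate (both diastereomers) | [Li+].[O-]C(c1ccc(OCc2ccccc2)cc1)C(c1cc(OCc2ccccc2)cc(OCc2ccccc2)c1)c1cc(cc(OCc2ccccc2)c1F)C(=O)OC(C)(C)C | intermediate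
10 | tert-butyl rac-(2R,3R)-7-(benzyloxy)-2-[4-(benzyloxy)phenyl]-3-[3,5-bis(benzyloxy)phenyl]-2,3-dihydro-1-benzofuran-5-carboxylate (trans, racemic) | CC(C)(C)OC(=O)c1cc(OCc2ccccc2)c2c(c1)[C@@H](c1cc(OCc3ccccc3)cc(OCc3ccccc3)c1)[C@H](c1ccc(OCc3ccccc3)cc1)O2 | intermediate
11 | rac-(2R,3R)-7-(benzyloxy)-2-[4-(benzyloxy)phenyl]-3-[3,5-bis(benzyloxy)phenyl]-2,3-dihydro-1-benzofuran-5-carboxylic acid | OC(=O)c1cc(OCc2ccccc2)c2c(c1)[C@@H](c1cc(OCc3ccccc3)cc(OCc3ccccc3)c1)[C@H](c1ccc(OCc3ccccc3)cc1)O2 | intermediate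
12 | (S)-2-(methoxymethyl)pyrrolidine | COC[C@@H]1CCCN1 | starting material
13 | rac-(2R,3R)-7-(benzyloxy)-2-[4-(benzyloxy)phenyl]-3-[3,5-bis(benzyloxy)phenyl]-2,3-dihydro-1-benzofuran-5-carbonyl chloride | ClC(=O)c1cc(OCc2ccccc2)c2c(c1)[C@@H](c1cc(OCc3ccccc3)cc(OCc3ccccc3)c1)[C@H](c1ccc(OCc3ccccc3)cc1)O2 | intermediate
14 | [(2R,3R)-7-(benzyloxy)-2-[4-(benzyloxy)phenyl]-3-[3,5-bis(benzyloxy)phenyl]-2,3-dihydro-1-benzofuran-5-yl][(2S)-2-(methoxymethyl)pyrrolidin-1-yl]methanone | COC[C@@H]1CCCN1C(=O)c1cc(OCc2ccccc2)c2c(c1)[C@@H](c1cc(OCc3ccccc3)cc(OCc3ccccc3)c1)[C@H](c1ccc(OCc3ccccc3)cc1)O2 | intermediate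
15 | 3,5-bis(benzyloxy)benzaldehyde | O=Cc1cc(OCc2ccccc2)cc(OCc2ccccc2)c1 | starting material
16 | 3,5-bis(benzyloxy)-2-bromobenzaldehyde | O=Cc1cc(OCc2ccccc2)cc(OCc2ccccc2)c1Br | intermediate
17 | rac-1-[3,5-bis(benzyloxy)phenyl]prop-2-en-1-ol | C=CC(O)c1cc(OCc2ccccc2)cc(OCc2ccccc2)c1 | intermediate
18 | 1,5-bis(benzyloxy)-2-bromo-3-(2-methoxyethenyl)benzene (E/Z mixture) | COC=Cc1cc(OCc2ccccc2)cc(OCc2ccccc2)c1Br | intermediate
19 | 2-[3,5-bis(benzyloxy)-2-bromophenyl]acetaldehyde | O=CCc1cc(OCc2ccccc2)cc(OCc2ccccc2)c1Br | intermediate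
20 | (2S,3R)-2-[3,5-bis(benzyloxy)-2-bromophenyl]-3-[3,5-bis(benzyloxy)phenyl]pent-4-enal | Brc1c(OCc2ccccc2)cc(OCc2ccccc2)cc1[C@@H](C=O)[C@H](c1cc(OCc2ccccc2)cc(OCc2ccccc2)c1)C=C | intermediate
21 | (2S,3R)-1-[4-(benzyloxy)phenyl]-2-[3,5-bis(benzyloxy)-2-bromophenyl]-3-[3,5-bis(benzyloxy)phenyl]pent-4-en-1-ol (both C1 epimers) | Brc1c(OCc2ccccc2)cc(OCc2ccccc2)cc1[C@@H](C(O)c1ccc(OCc2ccccc2)cc1)[C@H](c1cc(OCc2ccccc2)cc(OCc2ccccc2)c1)C=C | intermediate
22 | (2R,3S)-4-[4-(benzyloxy)phenyl]-3-[3,5-bis(benzyloxy)-2-bromophenyl]-2-[3,5-bis(benzyloxy)phenyl]-4-hydroxybutanal (both C4 epimers) | Brc1c(OCc2ccccc2)cc(OCc2ccccc2)cc1[C@@H](C(O)c1ccc(OCc2ccccc2)cc1)[C@H](c1cc(OCc2ccccc2)cc(OCc2ccccc2)c1)C=O | intermediate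
23 | (3R,4S)-5-[4-(benzyloxy)phenyl]-4-[3,5-bis(benzyloxy)-2-bromophenyl]-3-[3,5-bis(benzyloxy)phenyl]oxolan-2-ol (mixture at C2 and C5) | OC1OC(c2ccc(OCc3ccccc3)cc2)[C@H](c2cc(OCc3ccccc3)cc(OCc3ccccc3)c2Br)[C@@H]1c1cc(OCc2ccccc2)cc(OCc2ccccc2)c1 | intermediate
24 | (2S,3R)-1,4-bis[4-(benzyloxy)phenyl]-2-[3,5-bis(benzyloxy)-2-bromophenyl]-3-[3,5-bis(benzyloxy)phenyl]butane-1,4-diol (mixture at C1 and C4) | Brc1c(OCc2ccccc2)cc(OCc2ccccc2)cc1[C@@H](C(O)c1ccc(OCc2ccccc2)cc1)[C@H](c1cc(OCc2ccccc2)cc(OCc2ccccc2)c1)C(O)c1ccc(OCc2ccccc2)cc1 | intermediate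
25 | (2R,3S,4R,5S)-2,5-bis[4-(benzyloxy)phenyl]-3-[3,5-bis(benzyloxy)-2-bromophenyl]-4-[3,5-bis(benzyloxy)phenyl]oxolane | Brc1c(OCc2ccccc2)cc(OCc2ccccc2)cc1[C@@H]1[C@H](c2cc(OCc3ccccc3)cc(OCc3ccccc3)c2)[C@@H](c2ccc(OCc3ccccc3)cc2)O[C@H]1c1ccc(OCc2ccccc2)cc1 | intermediate
26 | {2,4-bis(benzyloxy)-6-[(2R,3S,4R,5S)-2,5-bis[4-(benzyloxy)phenyl]-4-[3,5-bis(benzyloxy)phenyl]oxolan-3-yl]phenyl}lithium | [Li]c1c(OCc2ccccc2)cc(OCc2ccccc2)cc1[C@@H]1[C@H](c2cc(OCc3ccccc3)cc(OCc3ccccc3)c2)[C@@H](c2ccc(OCc3ccccc3)cc2)O[C@H]1c1ccc(OCc2ccccc2)cc1 | intermediate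
27 | {2,4-bis(benzyloxy)-6-[(2R,3S,4R,5S)-2,5-bis[4-(benzyloxy)phenyl]-4-[3,5-bis(benzyloxy)phenyl]oxolan-3-yl]phenyl}[(2R,3R)-7-(benzyloxy)-2-[4-(benzyloxy)phenyl]-3-[3,5-bis(benzyloxy)phenyl]-2,3-dihydro-1-benzofuran-5-yl]methanone | O=C(c1cc(OCc2ccccc2)c2c(c1)[C@@H](c1cc(OCc3ccccc3)cc(OCc3ccccc3)c1)[C@H](c1ccc(OCc3ccccc3)cc1)O2)c1c(OCc2ccccc2)cc(OCc2ccccc2)cc1[C@@H]1[C@H](c2cc(OCc3ccccc3)cc(OCc3ccccc3)c2)[C@@H](c2ccc(OCc3ccccc3)cc2)O[C@H]1c1ccc(OCc2ccccc2)cc1 | intermediate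
28 | {4-(benzyloxy)-2-hydroxy-6-[(2R,3S,4R,5S)-2,5-bis[4-(benzyloxy)phenyl]-4-[3,5-bis(benzyloxy)phenyl]oxolan-3-yl]phenyl}[(2R,3R)-7-(benzyloxy)-2-[4-(benzyloxy)phenyl]-3-[3,5-bis(benzyloxy)phenyl]-2,3-dihydro-1-benzofuran-5-yl]methanone | O=C(c1cc(OCc2ccccc2)c2c(c1)[C@@H](c1cc(OCc3ccccc3)cc(OCc3ccccc3)c1)[C@H](c1ccc(OCc3ccccc3)cc1)O2)c1c(O)cc(OCc2ccccc2)cc1[C@@H]1[C@H](c2cc(OCc3ccccc3)cc(OCc3ccccc3)c2)[C@@H](c2ccc(OCc3ccccc3)cc2)O[C@H]1c1ccc(OCc2ccccc2)cc1 | intermediate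
29 | 5-(benzyloxy)-2-{hydroxy[(2R,3R)-7-(benzyloxy)-2-[4-(benzyloxy)phenyl]-3-[3,5-bis(benzyloxy)phenyl]-2,3-dihydro-1-benzofuran-5-yl]methyl}-3-[(2R,3S,4R,5S)-2,5-bis[4-(benzyloxy)phenyl]-4-[3,5-bis(benzyloxy)phenyl]oxolan-3-yl]phenol (both carbinol epimers) | OC(c1cc(OCc2ccccc2)c2c(c1)[C@@H](c1cc(OCc3ccccc3)cc(OCc3ccccc3)c1)[C@H](c1ccc(OCc3ccccc3)cc1)O2)c1c(O)cc(OCc2ccccc2)cc1[C@@H]1[C@H](c2cc(OCc3ccccc3)cc(OCc3ccccc3)c2)[C@@H](c2ccc(OCc3ccccc3)cc2)O[C@H]1c1ccc(OCc2ccccc2)cc1 | intermediate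
30 | 5-(benzyloxy)-2-{[(2R,3R)-7-(benzyloxy)-2-[4-(benzyloxy)phenyl]-3-[3,5-bis(benzyloxy)phenyl]-2,3-dihydro-1-benzofuran-5-yl](4-methylbenzenesulfonyl)methyl}-3-[(2R,3S,4R,5S)-2,5-bis[4-(benzyloxy)phenyl]-4-[3,5-bis(benzyloxy)phenyl]oxolan-3-yl]phenol (both epimers at the sulfonyl carbon) | Cc1ccc(cc1)S(=O)(=O)C(c1cc(OCc2ccccc2)c2c(c1)[C@@H](c1cc(OCc3ccccc3)cc(OCc3ccccc3)c1)[C@H](c1ccc(OCc3ccccc3)cc1)O2)c1c(O)cc(OCc2ccccc2)cc1[C@@H]1[C@H](c2cc(OCc3ccccc3)cc(OCc3ccccc3)c2)[C@@H](c2ccc(OCc3ccccc3)cc2)O[C@H]1c1ccc(OCc2ccccc2)cc1 | intermediate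
31 | (1R,4R,5R)-4,7,7-trimethyl-6-thiabicyclo[3.2.1]octane (isothiocineole) | C[C@@H]1CC[C@@H]2C[C@H]1SC2(C)C | starting material
32 | 4-(benzyloxy)benzyl bromide | BrCc1ccc(OCc2ccccc2)cc1 | starting material
33 | (1R,4R,5R)-6-[4-(benzyloxy)benzyl]-4,7,7-trimethyl-6-thiabicyclo[3.2.1]octan-6-ium trifluoromethanesulfonate (one diastereomer at sulfur, benzyl on the less hindered face; sulfur configuration not encoded) | C[C@@H]1CC[C@@H]2C[C@H]1[S+](Cc1ccc(OCc3ccccc3)cc1)C2(C)C.[O-]S(=O)(=O)C(F)(F)F | intermediate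
34 | 3-(benzyloxy)-6-{[(2R,3R)-7-(benzyloxy)-2-[4-(benzyloxy)phenyl]-3-[3,5-bis(benzyloxy)phenyl]-2,3-dihydro-1-benzofuran-5-yl]methylidene}-5-[(2R,3S,4R,5S)-2,5-bis[4-(benzyloxy)phenyl]-4-[3,5-bis(benzyloxy)phenyl]oxolan-3-yl]cyclohexa-2,4-dien-1-one | O=C1C=C(OCc2ccccc2)C=C([C@@H]2[C@H](c3cc(OCc4ccccc4)cc(OCc4ccccc4)c3)[C@@H](c3ccc(OCc4ccccc4)cc3)O[C@H]2c2ccc(OCc3ccccc3)cc2)C1=Cc1cc(OCc2ccccc2)c2c(c1)[C@@H](c1cc(OCc3ccccc3)cc(OCc3ccccc3)c1)[C@H](c1ccc(OCc3ccccc3)cc1)O2 | intermediate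
35 | sulfonium benzylide of 33: (1R,4R,5R)-4,7,7-trimethyl-6-thiabicyclo[3.2.1]octan-6-ium-6-yl[4-(benzyloxy)phenyl]methanide | C[C@@H]1CC[C@@H]2C[C@H]1[S+]([CH-]c1ccc(OCc3ccccc3)cc1)C2(C)C | intermediate
36 | (2S,3S)-6-(benzyloxy)-2-[4-(benzyloxy)phenyl]-3-[(2R,3R)-7-(benzyloxy)-2-[4-(benzyloxy)phenyl]-3-[3,5-bis(benzyloxy)phenyl]-2,3-dihydro-1-benzofuran-5-yl]-4-[(2R,3S,4R,5S)-2,5-bis[4-(benzyloxy)phenyl]-4-[3,5-bis(benzyloxy)phenyl]oxolan-3-yl]-2,3-dihydro-1-benzofuran | c1ccccc1COc1ccc([C@H]2Oc3cc(OCc6ccccc6)cc([C@@H]4[C@H](c5cc(OCc6ccccc6)cc(OCc6ccccc6)c5)[C@@H](c5ccc(OCc6ccccc6)cc5)O[C@H]4c4ccc(OCc6ccccc6)cc4)c3[C@@H]2c2cc(OCc6ccccc6)c3c(c2)[C@@H](c2cc(OCc6ccccc6)cc(OCc6ccccc6)c2)[C@H](c2ccc(OCc6ccccc6)cc2)O3)cc1 | intermediate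
37 | (2S,3S)-4-[(2R,3S,4R,5S)-4-(3,5-dihydroxyphenyl)-2,5-bis(4-hydroxyphenyl)oxolan-3-yl]-3-[(2R,3R)-3-(3,5-dihydroxyphenyl)-7-hydroxy-2-(4-hydroxyphenyl)-2,3-dihydro-1-benzofuran-5-yl]-2-(4-hydroxyphenyl)-2,3-dihydro-1-benzofuran-6-ol | Oc1ccc([C@H]2Oc3cc(O)cc([C@@H]4[C@H](c5cc(O)cc(O)c5)[C@@H](c5ccc(O)cc5)O[C@H]4c4ccc(O)cc4)c3[C@@H]2c2cc(O)c3c(c2)[C@@H](c2cc(O)cc(O)c2)[C@H](c2ccc(O)cc2)O3)cc1 | target

**Totals**

Total step count: 19.
Longest linear sequence: 11 steps (steps 1–6, 14, 15, 16, 18, 19 from 1; the branch from 15 through steps 7, 9–13, 14, 15, 16, 18, 19 is equally long).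

**Steps most likely to fail**

Step 4. The diarylmethyl anion may be consumed by acylation on the ester of a second molecule, alkoxide 9 may revert or dehydrate before it closes, and the ring closure may show a weak trans preference. The fallback sets out from 7 and comes back at 10, separating C–C bond formation from ring closure. The anion of 7 (LiN(i-Pr)2, 2 equiv, −78 °C) is acylated with methyl 4-(benzyloxy)benzoate to give the ketone tert-butyl 3-(benzyloxy)-5-{1-[3,5-bis(benzyloxy)phenyl]-2-[4-(benzyloxy)phenyl]-2-oxoethyl}-4-fluorobenzoate F1. NaBH4 reduces it to the alcohol tert-butyl 3-(benzyloxy)-5-{1-[3,5-bis(benzyloxy)phenyl]-2-[4-(benzyloxy)phenyl]-2-hydroxyethyl}-4-fluorobenzoate F2. Cs2CO3 in DMF at 60 °C then closes F2 by SNAr, under conditions too weakly basic for retro-addition, to 10, whose cis portion is converged in step 5.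

Step 10. The α-aryl aldehyde centre may lose its configuration through enol or enamine formation, and an arylacetaldehyde may self-condense faster than its enamine is allylated. The fallback sets out from 19 and 17 and comes back at 20, using an ester enolate equivalent instead of an enamine. Oxidation of 19 (NaClO2, NaH2PO4, 2-methyl-2-butene) gives 2-[3,5-bis(benzyloxy)-2-bromophenyl]acetic acid F3, which pentafluorophenol and dicyclohexylcarbodiimide convert into pentafluorophenyl 2-[3,5-bis(benzyloxy)-2-bromophenyl]acetate F4. Methyl chloroformate and pyridine convert 17 into 1-[3,5-bis(benzyloxy)phenyl]prop-2-en-1-yl methyl carbonate F5. F4 and F5 are joined by the known synergistic allylation of aryl acetic esters with a cyclometalated iridium phosphoramidite catalyst and the chiral isothiourea benzotetramisole, in which the ammonium enolate sets C2 and the iridium allyl complex sets C3. This gives pentafluorophenyl (2S,3R)-2-[3,5-bis(benzyloxy)-2-bromophenyl]-3-[3,5-bis(benzyloxy)phenyl]pent-4-enoate F6, which i-Bu2AlH at −78 °C reduces to 20.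

Step 18. Facial selectivity at C3 of the inner ring may be poor if reagent and substrate bias oppose, the semi-stabilised ylide may add slowly to the crowded quinone methide, and the quinone methide may dimerise. The fallback sets out from 28 and comes back at 36, forming the C2–C3 bond by carbenoid C–H insertion instead. Phenol 28 is alkylated with 32 (K2CO3, DMF) to {4-(benzyloxy)-2-{[4-(benzyloxy)phenyl]methoxy}-6-[(2R,3S,4R,5S)-2,5-bis[4-(benzyloxy)phenyl]-4-[3,5-bis(benzyloxy)phenyl]oxolan-3-yl]phenyl}[(2R,3R)-7-(benzyloxy)-2-[4-(benzyloxy)phenyl]-3-[3,5-bis(benzyloxy)phenyl]-2,3-dihydro-1-benzofuran-5-yl]methanone F7. Hydrazine hydrate with acetic acid in hot ethanol gives the hydrazone of F7 F8. MnO2 oxidises this to the diaryldiazomethane derived from F7 F9, which the chiral dirhodium carboxylate Rh2(PTAD)4 (whichever enantiomer gives 3S) turns into a donor/donor carbenoid that inserts into the ArO–CH2 bond. The product is the (2R,3S)-cis isomer of 36 at the inner dihydrobenzofuran F10. A catalytic amount of CF3CO2H then epimerises C2 through reversible C2–O ionisation to the trans compound 36.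

Further compounds
F1 | step 4 | tert-butyl 3-(benzyloxy)-5-{1-[3,5-bis(benzyloxy)phenyl]-2-[4-(benzyloxy)phenyl]-2-oxoethyl}-4-fluorobenzoate | CC(C)(C)OC(=O)c1cc(OCc2ccccc2)c(F)c(C(C(=O)c2ccc(OCc3ccccc3)cc2)c2cc(OCc3ccccc3)cc(OCc3ccccc3)c2)c1
F2 | step 4 | tert-butyl 3-(benzyloxy)-5-{1-[3,5-bis(benzyloxy)phenyl]-2-[4-(benzyloxy)phenyl]-2-hydroxyethyl}-4-fluorobenzoate | CC(C)(C)OC(=O)c1cc(OCc2ccccc2)c(F)c(C(C(O)c2ccc(OCc3ccccc3)cc2)c2cc(OCc3ccccc3)cc(OCc3ccccc3)c2)c1
F3 | step 10 | 2-[3,5-bis(benzyloxy)-2-bromophenyl]acetic acid | OC(=O)Cc1cc(OCc2ccccc2)cc(OCc2ccccc2)c1Br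
F4 | step 10 | pentafluorophenyl 2-[3,5-bis(benzyloxy)-2-bromophenyl]acetate | O=C(Cc1cc(OCc2ccccc2)cc(OCc2ccccc2)c1Br)Oc1c(F)c(F)c(F)c(F)c1F
F5 | step 10 | 1-[3,5-bis(benzyloxy)phenyl]prop-2-en-1-yl methyl carbonate | COC(=O)OC(C=C)c1cc(OCc2ccccc2)cc(OCc2ccccc2)c1
F6 | step 10 | pentafluorophenyl (2S,3R)-2-[3,5-bis(benzyloxy)-2-bromophenyl]-3-[3,5-bis(benzyloxy)phenyl]pent-4-enoate | Brc1c(OCc2ccccc2)cc(OCc2ccccc2)cc1[C@@H](C(=O)Oc1c(F)c(F)c(F)c(F)c1F)[C@H](c1cc(OCc2ccccc2)cc(OCc2ccccc2)c1)C=C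
F7 | step 18 | {4-(benzyloxy)-2-{[4-(benzyloxy)phenyl]methoxy}-6-[(2R,3S,4R,5S)-2,5-bis[4-(benzyloxy)phenyl]-4-[3,5-bis(benzyloxy)phenyl]oxolan-3-yl]phenyl}[(2R,3R)-7-(benzyloxy)-2-[4-(benzyloxy)phenyl]-3-[3,5-bis(benzyloxy)phenyl]-2,3-dihydro-1-benzofuran-5-yl]methanone | O=C(c1cc(OCc2ccccc2)c2c(c1)[C@@H](c1cc(OCc3ccccc3)cc(OCc3ccccc3)c1)[C@H](c1ccc(OCc3ccccc3)cc1)O2)c1c(OCc2ccc(OCc3ccccc3)cc2)cc(OCc2ccccc2)cc1[C@@H]1[C@H](c2cc(OCc3ccccc3)cc(OCc3ccccc3)c2)[C@@H](c2ccc(OCc3ccccc3)cc2)O[C@H]1c1ccc(OCc2ccccc2)cc1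
F8 | step 18 | hydrazone of F7 | NN=C(c1cc(OCc2ccccc2)c2c(c1)[C@@H](c1cc(OCc3ccccc3)cc(OCc3ccccc3)c1)[C@H](c1ccc(OCc3ccccc3)cc1)O2)c1c(OCc2ccc(OCc3ccccc3)cc2)cc(OCc2ccccc2)cc1[C@@H]1[C@H](c2cc(OCc3ccccc3)cc(OCc3ccccc3)c2)[C@@H](c2ccc(OCc3ccccc3)cc2)O[C@H]1c1ccc(OCc2ccccc2)cc1
F9 | step 18 | diaryldiazomethane derived from F7 | [N-]=[N+]=C(c1cc(OCc2ccccc2)c2c(c1)[C@@H](c1cc(OCc3ccccc3)cc(OCc3ccccc3)c1)[C@H](c1ccc(OCc3ccccc3)cc1)O2)c1c(OCc2ccc(OCc3ccccc3)cc2)cc(OCc2ccccc2)cc1[C@@H]1[C@H](c2cc(OCc3ccccc3)cc(OCc3ccccc3)c2)[C@@H](c2ccc(OCc3ccccc3)cc2)O[C@H]1c1ccc(OCc2ccccc2)cc1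
F10 | step 18 | (2R,3S)-cis isomer of 36 at the inner dihydrobenzofuran | c1ccccc1COc1ccc([C@@H]2Oc3cc(OCc6ccccc6)cc([C@@H]4[C@H](c5cc(OCc6ccccc6)cc(OCc6ccccc6)c5)[C@@H](c5ccc(OCc6ccccc6)cc5)O[C@H]4c4ccc(OCc6ccccc6)cc4)c3[C@@H]2c2cc(OCc6ccccc6)c3c(c2)[C@@H](c2cc(OCc6ccccc6)cc(OCc6ccccc6)c2)[C@H](c2ccc(OCc6ccccc6)cc2)O3)cc1
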